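**Retrosynthetic overview**
1. The side chain is finished last: E-selective cross-metathesis of a 2-allyl chroman with 2-methylbut-3-en-2-ol; the C3 acetate comes from a C3 silyl ether.
2. The pyran ring is cut at O1–C8a and C2–C3 (and at C2–C1′). Three components are joined in one pot: an arylacetaldehyde (C3, C4 and the benzo ring with fluorine on C8a), acetyl(tert-butyl)dimethylsilane (C2 and its methyl group, used as an acyl anion) and allylzinc bromide (C1′–C3′).
3. Enabling features: the methyl ester on C6 of the benzo ring is para to C8a, so a fluoride on C8a can be displaced by the C2 alkoxide (SNAr). The vicinal C2–O1/C3–O3 pattern of the pyran ring is a masked acyloin, so C2 and C3 are both carbonyl carbons and can be joined after polarity reversal of one of them (cross silyl benzoin).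
4. Stereocontrol: C3 by the chiral phosphite catalyst during C2–C3 bond formation; C2 by chelation-controlled allyl transfer relayed from C3.
5. Ring order: the benzene ring is bought; the pyran ring is the only ring made and is closed in the key step.

Key step: step 4

Remark: chroman numbering is used (O1, C2, C3, C4, C4a, C5–C8, C8a; side chain C1′–C4′); the TADDOL phosphite enantiomer that gives the (R)-silyloxy ketone is the one used.

**Step 1**
Reactants: 1 methyl 3-bromo-4-fluorobenzoate; 2 2-[(E)-2-ethoxyethenyl]-4,4,5,5-tetramethyl-1,3,2-dioxaborolane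
Product: 3 methyl 3-[(E)-2-ethoxyethenyl]-4-fluorobenzoate
Conditions: Pd(dppf)Cl2 (3 mol%), K3PO4, 1,4-dioxane/H2O, 80 °C
Reagents that add atoms: none
Why: Suzuki–Miyaura coupling of the aryl bromide with the 2-ethoxyvinyl boronate (an acetaldehyde enolate equivalent) should occur at the C–Br bond only, the C–F bond and the methyl ester being inert under these mild phosphate conditions; no stereocenter is formed.

**Step 2**
Reactants: 3 methyl 3-[(E)-2-ethoxyethenyl]-4-fluorobenzoate
Product: 4 methyl 4-fluoro-3-(2-oxoethyl)benzoate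
Conditions: 2 M aq. HCl, THF, rt to 40 °C; used crude and fresh
Reagents that add atoms: water, O
Why: Acid-catalysed enol ether hydrolysis (C-protonation, hydration, loss of ethanol) should unmask the arylacetaldehyde without touching the ester; no stereocenter is formed.

**Step 3**
Reactants: 5 ethyl vinyl ether
Product: 8 acetyl(tert-butyl)dimethylsilane [1-(tert-butyldimethylsilyl)ethan-1-one], via (1-ethoxyethenyl)lithium 6 (not isolated), via silyl enol ether 7 (not isolated)
Conditions: t-BuLi, THF, −78 to 0 °C; t-BuMe2SiCl, −78 °C to rt; 1 M aq. HCl, acetone, rt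
Reagents that add atoms: tert-butyl(chloro)dimethylsilane, CC(C)(C)[Si](C)(C)Cl; water, O
Why: Alpha-lithiation of the vinyl ether, C-silylation and enol ether hydrolysis is the standard acylsilane synthesis and should give the acetylsilane that serves as the acetyl anion donor; no stereocenter is formed.

**Step 4**
Reactants: 8 acetyl(tert-butyl)dimethylsilane; 4 methyl 4-fluoro-3-(2-oxoethyl)benzoate
Product: 12 methyl (2R,3R)-3-{[tert-butyl(dimethyl)silyl]oxy}-2-methyl-2-(prop-2-en-1-yl)-3,4-dihydro-2H-1-benzopyran-6-carboxylate, via silyloxy ketone 9 (not isolated), via bromozinc alkoxide 10 (not isolated), via potassium alkoxide 11 (not isolated)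
Conditions: 8 (1.2 equiv), TADDOL cyclic H-phosphonate [(TADDOLate)P(O)H, TADDOL = trans-2,2-dimethyl-α,α,α′,α′-tetraphenyl-1,3-dioxolane-4,5-dimethanol] (10 mol%; the antipode that furnishes (R)-9), n-BuLi (10 mol%), THF, 0 °C to rt, 4 added slowly; solvent exchange to CH2Cl2; allylZnBr (1.5 equiv), −78 °C; KN(SiMe3)2 (3 equiv), DMPU, −78 to 0 °C
Reagents that add atoms: allylzinc bromide, C=CC[Zn]Br
Why: The lithium phosphite adds to acylsilane 8 and a 1,2-Brook rearrangement turns its carbonyl carbon (the future C2) into a silyloxy-phosphonate carbanion, an acetyl anion equivalent that attacks the aldehyde carbon of 4 (the future C3), after which 1,4-silyl transfer to the new alkoxide and loss of the phosphite release ketone 9, so that two carbonyl carbons of like polarity are joined by umpolung and O3 leaves the event already capped (cross silyl benzoin reaction under metallophosphite catalysis). The chiral TADDOL phosphite selects the aldehyde face and so sets C3 (R); allylzinc bromide then adds to the C2 ketone of 9 through a five-membered zinc chelate between the ketone oxygen and the silyloxy oxygen (Cram chelate model, the known reaction type being the chelation-controlled organozinc addition to alpha-silyloxy ketones), anti to the C4 methylene, which sets C2 (R) with the allyl group cis to O3. Transmetalation of 10 with KN(SiMe3)2 gives potassium alkoxide 11, whose O1 attacks C8a in an addition–elimination (SNAr) displacement of fluoride, a six-membered ring closure that forms the pyran ring and is possible because the C6 ester para to C8a stabilises the Meisenheimer intermediate. The step needs the regiochemistry ketone at C2 and silyl ether at C3, which the Brook and silyl-transfer mechanism fixes, ketone-over-ester chemoselectivity, which the low temperature and the mild allylzinc reagent should secure, and closure through O1 instead of O3, which is secured because O3 carries the bulky tert-butyldimethylsilyl group that is slow to shift to the hindered tertiary alkoxide.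

**Step 5**
Reactants: 12 methyl (2R,3R)-3-{[tert-butyl(dimethyl)silyl]oxy}-2-methyl-2-(prop-2-en-1-yl)-3,4-dihydro-2H-1-benzopyran-6-carboxylate
Product: 13 methyl (2R,3R)-3-hydroxy-2-methyl-2-(prop-2-en-1-yl)-3,4-dihydro-2H-1-benzopyran-6-carboxylate
Conditions: Bu4NF, AcOH, THF, 0 °C to rt
Reagents that add atoms: none
Why: Fluoride-mediated desilylation, buffered with acetic acid so that the methyl ester is not attacked, should free the C3 alcohol with both stereocenters untouched.

**Step 6**
Reactants: 13 methyl (2R,3R)-3-hydroxy-2-methyl-2-(prop-2-en-1-yl)-3,4-dihydro-2H-1-benzopyran-6-carboxylate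
Product: 14 methyl (2R,3R)-3-(acetyloxy)-2-methyl-2-(prop-2-en-1-yl)-3,4-dihydro-2H-1-benzopyran-6-carboxylate
Conditions: Ac2O, pyridine, DMAP (cat.), CH2Cl2, rt
Reagents that add atoms: acetic anhydride, CC(=O)OC(C)=O
Why: DMAP-catalysed O-acylation (nucleophilic catalysis through the N-acetylpyridinium ion) should esterify the only hydroxyl group, hindered but secondary, with retention at C3.

**Step 7**
Reactants: 14 methyl (2R,3R)-3-(acetyloxy)-2-methyl-2-(prop-2-en-1-yl)-3,4-dihydro-2H-1-benzopyran-6-carboxylate; 15 2-methylbut-3-en-2-ol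
Product: 16 methyl (2R,3R)-3-(acetyloxy)-2-[(2E)-4-hydroxy-4-methylpent-2-en-1-yl]-2-methyl-3,4-dihydro-2H-1-benzopyran-6-carboxylate (target)
Conditions: 15 (5 equiv), second-generation Grubbs catalyst RuCl2(=CHPh)(PCy3)(H2IMes) (5 mol%), CH2Cl2, 40 °C
Reagents that add atoms: none
Why: Olefin cross-metathesis between the terminal allyl group and the hindered tertiary allylic alcohol, which homodimerises slowly and is used in excess, should install the side chain with the sterically and thermodynamically favoured E geometry and loss of ethene, without effect on C2, C3, the acetate or the benzoate.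

**Compound list**
1 | methyl 3-bromo-4-fluorobenzoate | COC(=O)c1ccc(F)c(Br)c1 | starting material
2 | 2-[(E)-2-ethoxyethenyl]-4,4,5,5-tetramethyl-1,3,2-dioxaborolane | CCO/C=C/B1OC(C)(C)C(C)(C)O1 | starting material
3 | methyl 3-[(E)-2-ethoxyethenyl]-4-fluorobenzoate | COC(=O)c1ccc(F)c(/C=C/OCC)c1 | intermediate
4 | methyl 4-fluoro-3-(2-oxoethyl)benzoate | COC(=O)c1ccc(F)c(CC=O)c1 | intermediate
5 | ethyl vinyl ether (ethoxyethene) | C=COCC | starting material
6 | (1-ethoxyethenyl)lithium | [Li]C(=C)OCC | intermediate
7 | tert-butyl(1-ethoxyethenyl)dimethylsilane | C=C(OCC)[Si](C)(C)C(C)(C)C | intermediate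
8 | acetyl(tert-butyl)dimethylsilane | CC(=O)[Si](C)(C)C(C)(C)C | intermediate
9 | methyl 3-[(2R)-2-{[tert-butyl(dimethyl)silyl]oxy}-3-oxobutyl]-4-fluorobenzoate | COC(=O)c1ccc(F)c(c1)C[C@@H](O[Si](C)(C)C(C)(C)C)C(C)=O | intermediate
10 | bromozinc alkoxide of methyl 3-[(2R,3R)-2-{[tert-butyl(dimethyl)silyl]oxy}-3-hydroxy-3-methylhex-5-en-1-yl]-4-fluorobenzoate | COC(=O)c1ccc(F)c(c1)C[C@@H](O[Si](C)(C)C(C)(C)C)[C@@](C)(CC=C)O[Zn]Br | intermediate
11 | potassium alkoxide of methyl 3-[(2R,3R)-2-{[tert-butyl(dimethyl)silyl]oxy}-3-hydroxy-3-methylhex-5-en-1-yl]-4-fluorobenzoate | COC(=O)c1ccc(F)c(c1)C[C@@H](O[Si](C)(C)C(C)(C)C)[C@@](C)(CC=C)[O-].[K+] | intermediate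
12 | methyl (2R,3R)-3-{[tert-butyl(dimethyl)silyl]oxy}-2-methyl-2-(prop-2-en-1-yl)-3,4-dihydro-2H-1-benzopyran-6-carboxylate | COC(=O)c1ccc2c(c1)C[C@@H](O[Si](C)(C)C(C)(C)C)[C@@](C)(CC=C)O2 | intermediate
13 | methyl (2R,3R)-3-hydroxy-2-methyl-2-(prop-2-en-1-yl)-3,4-dihydro-2H-1-benzopyran-6-carboxylate | COC(=O)c1ccc2c(c1)C[C@@H](O)[C@@](C)(CC=C)O2 | intermediate
14 | methyl (2R,3R)-3-(acetyloxy)-2-methyl-2-(prop-2-en-1-yl)-3,4-dihydro-2H-1-benzopyran-6-carboxylate | COC(=O)c1ccc2c(c1)C[C@@H](OC(C)=O)[C@@](C)(CC=C)O2 | intermediate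
15 | 2-methylbut-3-en-2-ol | C=CC(C)(C)O | starting material
16 | methyl (2R,3R)-3-(acetyloxy)-2-[(2E)-4-hydroxy-4-methylpent-2-en-1-yl]-2-methyl-3,4-dihydro-2H-1-benzopyran-6-carboxylate | COC(=O)c1ccc2c(c1)C[C@@H](OC(C)=O)[C@@](C)(C/C=C/C(C)(C)O)O2 | target

**Step count and risks**
Total step count: 7. Longest linear sequence: 6 steps (1, 2, 4, 5, 6, 7); step 3 is a one-step side branch.

Steps most likely to fail:

1. Step 4. What may go wrong:
   - proton transfer from the enolisable aldehyde 4 to the silyloxy-phosphonate carbanion, or poor facial selectivity in the C2–C3 bond formation (this acetylsilane/arylacetaldehyde pairing may need catalyst tuning);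
   - loss of chelation control in the allyl transfer;
   - a 1,2-silyl shift followed by five-membered ring closure through O3.

   The fallback is stepwise and uses an ether instead of a silyl group on O3. It sets out from 1: a Heck reaction with but-3-en-2-ol (Pd(OAc)2, Bu4NCl, NaHCO3, DMF) should give methyl 4-fluoro-3-(3-oxobutyl)benzoate F1. L-Proline-catalysed alpha-aminoxylation with nitrosobenzene at the methylene carbon should give methyl 3-[(2R)-2-(anilinooxy)-3-oxobutyl]-4-fluorobenzoate F2, and N–O cleavage (Zn, AcOH, THF) the hydroxy ketone methyl 4-fluoro-3-[(2R)-2-hydroxy-3-oxobutyl]benzoate F3. 4-Methoxybenzyl trichloroacetimidate with La(OTf)3 (cat.) should give the 4-methoxybenzyl ether F4. Chelation-controlled allylation (allylmagnesium bromide, CH2Cl2/Et2O, −78 °C) should give the tertiary alcohol methyl 4-fluoro-3-[(2R,3R)-3-hydroxy-2-(4-methoxybenzyloxy)-3-methylhex-5-en-1-yl]benzoate F5, and KN(SiMe3)2 in THF/DMPU should close the ring to the chroman 4-methoxybenzyl ether F6. DDQ (CH2Cl2, pH 7 buffer) then removes the ether and returns to the route at 13.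

2. Step 2. What may go wrong: aldol self-condensation and air oxidation of the arylacetaldehyde 4 during acid hydrolysis and isolation. The fallback sets out from 1: Suzuki–Miyaura coupling with vinylboronic acid pinacol ester (Pd(dppf)Cl2, K3PO4) should give methyl 3-ethenyl-4-fluorobenzoate F7, and anti-Markovnikov hydroboration–oxidation (9-BBN, then NaBO3) the storable alcohol methyl 4-fluoro-3-(2-hydroxyethyl)benzoate F8. Dess–Martin periodinane oxidation immediately before use returns to the route at 4, which is carried into step 4 as a solution.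

3. Step 7. What may go wrong: slow turnover at the allyl group next to the quaternary carbon C2, with competing homodimerisation of 14 or double-bond migration. The fallback uses carbonyl olefination instead of metathesis and sets out from 14: ozonolysis (O3, CH2Cl2, −78 °C; PPh3) should give the aldehyde methyl (2R,3R)-3-(acetyloxy)-2-methyl-2-(2-oxoethyl)-3,4-dihydro-2H-1-benzopyran-6-carboxylate F9. Julia–Kocienski olefination with pre-metalated 5-{[2-methyl-2-(triethylsilyloxy)propyl]sulfonyl}-1-phenyl-1H-tetrazole (KN(SiMe3)2, THF, −78 °C) should give the E-configured triethylsilyl ether of the target F10. Mild desilylation (HF·pyridine, THF) returns to the route at 16.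

**Further compounds**
F1 | step 4 | methyl 4-fluoro-3-(3-oxobutyl)benzoate | COC(=O)c1ccc(F)c(CCC(C)=O)c1
F2 | step 4 | methyl 3-[(2R)-2-(anilinooxy)-3-oxobutyl]-4-fluorobenzoate | COC(=O)c1ccc(F)c(c1)C[C@@H](ONc1ccccc1)C(C)=O
F3 | step 4 | methyl 4-fluoro-3-[(2R)-2-hydroxy-3-oxobutyl]benzoate | COC(=O)c1ccc(F)c(c1)C[C@@H](O)C(C)=O
F4 | step 4 | methyl 4-fluoro-3-[(2R)-2-(4-methoxybenzyloxy)-3-oxobutyl]benzoate | COC(=O)c1ccc(F)c(c1)C[C@@H](OCc1ccc(OC)cc1)C(C)=O
F5 | step 4 | methyl 4-fluoro-3-[(2R,3R)-3-hydroxy-2-(4-methoxybenzyloxy)-3-methylhex-5-en-1-yl]benzoate | COC(=O)c1ccc(F)c(c1)C[C@@H](OCc1ccc(OC)cc1)[C@@](C)(CC=C)O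
F6 | step 4 | methyl (2R,3R)-3-(4-methoxybenzyloxy)-2-methyl-2-(prop-2-en-1-yl)-3,4-dihydro-2H-1-benzopyran-6-carboxylate | COC(=O)c1ccc2c(c1)C[C@@H](OCc1ccc(OC)cc1)[C@@](C)(CC=C)O2
F7 | step 2 | methyl 3-ethenyl-4-fluorobenzoate | COC(=O)c1ccc(F)c(C=C)c1
F8 | step 2 | methyl 4-fluoro-3-(2-hydroxyethyl)benzoate | COC(=O)c1ccc(F)c(CCO)c1
F9 | step 7 | methyl (2R,3R)-3-(acetyloxy)-2-methyl-2-(2-oxoethyl)-3,4-dihydro-2H-1-benzopyran-6-carboxylate | COC(=O)c1ccc2c(c1)C[C@@H](OC(C)=O)[C@@](C)(CC=O)O2
F10 | step 7 | methyl (2R,3R)-3-(acetyloxy)-2-methyl-2-[(2E)-4-methyl-4-(triethylsilyloxy)pent-2-en-1-yl]-3,4-dihydro-2H-1-benzopyran-6-carboxylate | COC(=O)c1ccc2c(c1)C[C@@H](OC(C)=O)[C@@](C)(C/C=C/C(C)(C)O[Si](CC)(CC)CC)O2
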